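**Strategy.** The route rests on disconnecting the aryl ether bond O1–C8a of the dihydropyranone ring (ring C). The key step is an intramolecular SNAr: the C2 alkoxide of an (S)-configured open-chain β-hydroxy ketone displaces fluoride from C8a of ring A. It exploits the C4 carbonyl, which sits ortho to C8a and makes that carbon electrophilic, and it fixes the ring A prenyl group at C6 because only C8a carries a leaving group. The C2–O bond is never broken, so configuration is retained. The precursor comes from copper-catalysed asymmetric β-borylation and oxidation of a 2'-fluorochalcone built from two MOM-protected fragments made by directed ortho-lithiation.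

Key step: step 8

Assumption: the sense of induction of the Josiphos ligand in step 7 is taken from simple β-aryl enones; if analysis of 20 shows the opposite configuration, the mirror-image ligand is used and nothing else changes.

**Step 1**
Reactants: 1 5-fluororesorcinol; 2 chloromethyl methyl ether
Product: 3 1-fluoro-3,5-bis(methoxymethoxy)benzene
Conditions: NaH, MOMCl, DMF, 0 °C → rt
Reagents that add atoms: chloromethyl methyl ether 2, COCCl
Why: Williamson-type O-alkylation of both phenoxides gives the bis-MOM ether, whose acetal oxygens later direct both ring lithiations and which mild acid removes at the end.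

**Step 2**
Reactants: 3 1-fluoro-3,5-bis(methoxymethoxy)benzene; 4 prenyl bromide (1-bromo-3-methylbut-2-ene)
Product: 6 5-fluoro-1,3-bis(methoxymethoxy)-2-(3-methylbut-2-en-1-yl)benzene, via aryllithium 5 (not isolated)
Conditions: n-BuLi, THF, −20 °C; CuI (10 mol%), prenyl bromide, −78 °C → rt
Reagents that add atoms: prenyl bromide 4, CC(C)=CCBr
Why: Directed ortho-metalation followed by copper-catalysed allylation: with n-BuLi the C–H flanked by two coordinating MOM ethers is removed in preference to the C–H next to fluorine, and the aryl nucleophile attacks the unhindered CH2 terminus of prenyl bromide to give the linear prenyl arene.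

**Step 3**
Reactants: 6 5-fluoro-1,3-bis(methoxymethoxy)-2-(3-methylbut-2-en-1-yl)benzene; 7 N-methoxy-N-methylacetamide
Product: 10 1-[6-fluoro-2,4-bis(methoxymethoxy)-3-(3-methylbut-2-en-1-yl)phenyl]ethan-1-one, via aryllithium 8 (not isolated), via tetrahedral lithium adduct 9 (not isolated)
Conditions: s-BuLi, THF, −78 °C; MeC(O)N(OMe)Me, −78 → 0 °C; H2O
Reagents that add atoms: N-methoxy-N-methylacetamide 7, CC(=O)N(C)OC
Why: Directed ortho-metalation at the only ring C–H type left (flanked by F and OMOM, kinetically favoured over the allylic CH2) and Weinreb ketone synthesis, in which the stable chelated adduct 9 prevents double addition and the low temperature keeps the ortho-fluoroaryllithium from losing LiF.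

**Step 4**
Reactants: 11 isovanillin (3-hydroxy-4-methoxybenzaldehyde); 2 chloromethyl methyl ether
Product: 12 4-methoxy-3-(methoxymethoxy)benzaldehyde
Conditions: NaH, MOMCl, DMF, 0 °C → rt
Reagents that add atoms: chloromethyl methyl ether 2, COCCl
Why: Williamson-type O-alkylation of the phenoxide; the non-enolisable aldehyde is untouched.

**Step 5**
Reactants: 12 4-methoxy-3-(methoxymethoxy)benzaldehyde; 4 prenyl bromide
Product: 16 4-methoxy-3-(methoxymethoxy)-2-(3-methylbut-2-en-1-yl)benzaldehyde, via lithium α-amino alkoxide 13 (not isolated), via ring-lithiated α-amino alkoxide 14 (not isolated), via prenylated α-amino alkoxide 15 (not isolated)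
Conditions: LiN(Me)CH2CH2NMe2, THF, −20 °C; n-BuLi (3 equiv), −20 °C; CuBr·SMe2 (cat.), prenyl bromide (excess), −78 °C → rt; H2O
Reagents that add atoms: prenyl bromide 4, CC(C)=CCBr
Why: Comins-type directed ortho-lithiation: the lithium amide adds to the aldehyde to give α-amino alkoxide 13, which protects the carbonyl and, together with the neighbouring MOM ether, directs n-BuLi to C2 between them, and allylation followed by aqueous work-up releases the aldehyde.

**Step 6**
Reactants: 10 1-[6-fluoro-2,4-bis(methoxymethoxy)-3-(3-methylbut-2-en-1-yl)phenyl]ethan-1-one; 16 4-methoxy-3-(methoxymethoxy)-2-(3-methylbut-2-en-1-yl)benzaldehyde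
Product: 17 (2E)-1-[6-fluoro-2,4-bis(methoxymethoxy)-3-(3-methylbut-2-en-1-yl)phenyl]-3-[4-methoxy-3-(methoxymethoxy)-2-(3-methylbut-2-en-1-yl)phenyl]prop-2-en-1-one
Conditions: KOH (aq.), EtOH, 0 °C → rt
Reagents that add atoms: none
Why: Claisen–Schmidt condensation (crossed aldol then E1cB dehydration) between the only enolisable partner 10 and the non-enolisable aldehyde 16 gives the conjugated E-enone, the MOM ethers and the aryl fluoride being stable to hydroxide in aqueous ethanol at room temperature.

**Step 7**
Reactants: 17 the 2'-fluorochalcone; 18 bis(pinacolato)diboron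
Product: 20 (3S)-1-[6-fluoro-2,4-bis(methoxymethoxy)-3-(3-methylbut-2-en-1-yl)phenyl]-3-hydroxy-3-[4-methoxy-3-(methoxymethoxy)-2-(3-methylbut-2-en-1-yl)phenyl]propan-1-one, via β-boryl ketone 19 (not isolated)
Conditions: CuCl (3 mol%), (R,SP)-Josiphos (3 mol%), NaOt-Bu (5 mol%), B2pin2, MeOH (2 equiv), THF, rt; then NaBO3·4H2O, THF/H2O, 0 °C → rt
Reagents that add atoms: sodium perborate (supplies the hydroxyl oxygen), [Na+].[Na+].O[B-]1(O)OO[B-](O)(O)OO1; bis(pinacolato)diboron 18 (leaves the Bpin group in 19 only), CC1(C)OB(OC1(C)C)B1OC(C)(C)C(C)(C)O1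
Why: Copper-catalysed asymmetric conjugate borylation (β-boration of an enone): the Josiphos-bound copper boryl adds boron to one face of C3, which sets the (S) C–B centre under ligand control, and perborate oxidation with retention (1,2-migration from boron to oxygen) converts it into the (S)-carbinol without touching the unactivated prenyl olefins.

**Step 8**
Reactants: 20 the (3S)-β-hydroxy ketone
Product: 22 (2S)-2-[4-methoxy-3-(methoxymethoxy)-2-(3-methylbut-2-en-1-yl)phenyl]-5,7-bis(methoxymethoxy)-6-(3-methylbut-2-en-1-yl)-2,3-dihydro-4H-chromen-4-one, via potassium alkoxide 21 (not isolated)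
Conditions: KN(SiMe3)2 (1.0 equiv), THF, −78 → −30 °C; AcOH, −30 °C
Reagents that add atoms: none
Why: Deprotonation gives alkoxide 21, whose oxygen adds to C8a (bearing F, ortho to the C4 carbonyl) to form a Meisenheimer complex delocalised into the C4a–C4=O unit, and loss of fluoride restores aromatic ring A (addition–elimination SNAr). The closest known reaction type is the intramolecular SNAr etherification of alkoxides with ortho-fluoroaryl ketones to chroman-4-ones and of fluoroarene-tethered alkoxides to flavans. The single ring closed is the six-membered ring C, by attack on sp2 carbon C8a, formally a 6-endo-trig conjugate addition to C8a=C4a–C4=O followed by elimination. No stereocentre is created: C2 is retained because its C–O bond is not broken, the configuration having been set in step 7. The step needs cyclisation to outrun retro-aldol cleavage and E1cB dehydration of the aldolate, which the carbonyl-activated C–F bond, the placement of both MOM ethers meta (not ortho or para) to C8a, the low temperature and the exactly stoichiometric base (spent as insoluble KF) should secure. Regioselectivity is built in, since the other ortho carbon C5 carries OMOM and no leaving group, so the prenyl group ends at C6.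

**Step 9**
Reactants: 22 the tris-MOM flavanone
Product: 23 (2S)-5,7-dihydroxy-2-[3-hydroxy-4-methoxy-2-(3-methylbut-2-en-1-yl)phenyl]-6-(3-methylbut-2-en-1-yl)-2,3-dihydro-4H-chromen-4-one
Conditions: HCl (ca. 1 M, from AcCl/MeOH), MeOH/THF, 0 °C → rt
Reagents that add atoms: none
Why: Acid-catalysed cleavage of the three MOM acetals by transacetalisation to methanol; dilute acid at or below room temperature should leave the prenyl olefins uncyclised, and in the absence of base C2 cannot epimerise through ring opening to the chalcone.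

**Compound list**

1 | 5-fluororesorcinol (5-fluorobenzene-1,3-diol) | Oc1cc(O)cc(F)c1 | starting material
2 | chloromethyl methyl ether | COCCl | starting material
3 | 1-fluoro-3,5-bis(methoxymethoxy)benzene | COCOc1cc(F)cc(OCOC)c1 | intermediate
4 | prenyl bromide (1-bromo-3-methylbut-2-ene) | CC(C)=CCBr | starting material
5 | [4-fluoro-2,6-bis(methoxymethoxy)phenyl]lithium | [Li]c1c(OCOC)cc(F)cc1OCOC | intermediate
6 | 5-fluoro-1,3-bis(methoxymethoxy)-2-(3-methylbut-2-en-1-yl)benzene | COCOc1cc(F)cc(OCOC)c1CC=C(C)C | intermediate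
7 | N-methoxy-N-methylacetamide | CC(=O)N(C)OC | starting material
8 | [6-fluoro-2,4-bis(methoxymethoxy)-3-(3-methylbut-2-en-1-yl)phenyl]lithium | [Li]c1c(F)cc(OCOC)c(CC=C(C)C)c1OCOC | intermediate
9 | lithium 1-[6-fluoro-2,4-bis(methoxymethoxy)-3-(3-methylbut-2-en-1-yl)phenyl]-1-[methoxy(methyl)amino]ethan-1-olate | [Li+].CC([O-])(N(C)OC)c1c(F)cc(OCOC)c(CC=C(C)C)c1OCOC | intermediate
10 | 1-[6-fluoro-2,4-bis(methoxymethoxy)-3-(3-methylbut-2-en-1-yl)phenyl]ethan-1-one | CC(=O)c1c(F)cc(OCOC)c(CC=C(C)C)c1OCOC | intermediate
11 | isovanillin (3-hydroxy-4-methoxybenzaldehyde) | COc1ccc(C=O)cc1O | starting material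
12 | 4-methoxy-3-(methoxymethoxy)benzaldehyde | COCOc1cc(C=O)ccc1OC | intermediate
13 | lithium {[2-(dimethylamino)ethyl](methyl)amino}[4-methoxy-3-(methoxymethoxy)phenyl]methanolate | [Li+].[O-]C(N(C)CCN(C)C)c1ccc(OC)c(OCOC)c1 | intermediate
14 | 2-lithio derivative of 13 (lithium at the ring carbon between the carbinol carbon and OMOM) | [Li+].[O-]C(N(C)CCN(C)C)c1ccc(OC)c(OCOC)c1[Li] | intermediate
15 | 2-(3-methylbut-2-en-1-yl) derivative of 13 | [Li+].[O-]C(N(C)CCN(C)C)c1ccc(OC)c(OCOC)c1CC=C(C)C | intermediate
16 | 4-methoxy-3-(methoxymethoxy)-2-(3-methylbut-2-en-1-yl)benzaldehyde | COc1ccc(C=O)c(CC=C(C)C)c1OCOC | intermediate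
17 | (2E)-1-[6-fluoro-2,4-bis(methoxymethoxy)-3-(3-methylbut-2-en-1-yl)phenyl]-3-[4-methoxy-3-(methoxymethoxy)-2-(3-methylbut-2-en-1-yl)phenyl]prop-2-en-1-one | COc1ccc(/C=C/C(=O)c2c(F)cc(OCOC)c(CC=C(C)C)c2OCOC)c(CC=C(C)C)c1OCOC | intermediate
18 | bis(pinacolato)diboron | CC1(C)OB(OC1(C)C)B1OC(C)(C)C(C)(C)O1 | starting material
19 | (3S)-1-[6-fluoro-2,4-bis(methoxymethoxy)-3-(3-methylbut-2-en-1-yl)phenyl]-3-[4-methoxy-3-(methoxymethoxy)-2-(3-methylbut-2-en-1-yl)phenyl]-3-(4,4,5,5-tetramethyl-1,3,2-dioxaborolan-2-yl)propan-1-one | COc1ccc([C@@H](B2OC(C)(C)C(C)(C)O2)CC(=O)c2c(F)cc(OCOC)c(CC=C(C)C)c2OCOC)c(CC=C(C)C)c1OCOC | intermediate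
20 | (3S)-1-[6-fluoro-2,4-bis(methoxymethoxy)-3-(3-methylbut-2-en-1-yl)phenyl]-3-hydroxy-3-[4-methoxy-3-(methoxymethoxy)-2-(3-methylbut-2-en-1-yl)phenyl]propan-1-one | COc1ccc([C@@H](O)CC(=O)c2c(F)cc(OCOC)c(CC=C(C)C)c2OCOC)c(CC=C(C)C)c1OCOC | intermediate
21 | potassium alkoxide of 20 (potassium (1S)-3-aryl-3-oxo-1-arylpropan-1-olate) | [K+].COc1ccc([C@@H]([O-])CC(=O)c2c(F)cc(OCOC)c(CC=C(C)C)c2OCOC)c(CC=C(C)C)c1OCOC | intermediate
22 | (2S)-2-[4-methoxy-3-(methoxymethoxy)-2-(3-methylbut-2-en-1-yl)phenyl]-5,7-bis(methoxymethoxy)-6-(3-methylbut-2-en-1-yl)-2,3-dihydro-4H-chromen-4-one | COc1ccc([C@@H]2CC(=O)c3c(cc(OCOC)c(CC=C(C)C)c3OCOC)O2)c(CC=C(C)C)c1OCOC | intermediate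
23 | (2S)-5,7-dihydroxy-2-[3-hydroxy-4-methoxy-2-(3-methylbut-2-en-1-yl)phenyl]-6-(3-methylbut-2-en-1-yl)-2,3-dihydro-4H-chromen-4-one | COc1ccc([C@@H]2CC(=O)c3c(cc(O)c(CC=C(C)C)c3O)O2)c(CC=C(C)C)c1O | target

**Step count and risk**

Total steps: 9. Longest linear sequence: 7 steps (1, 2, 3, 6, 7, 8, 9, from 5-fluororesorcinol); the aldehyde fragment takes 2 steps (4, 5) and joins at step 6.

The three steps most likely to fail:

1. Step 8. Retro-aldol fragmentation of alkoxide 21 with recombination (erosion of configuration at C2), or base-induced dehydration back to the chalcone, may compete with ring closure. The fallback removes the carbonyl for the ring closure and sets out from 20. Reduction with NaBH4 in MeOH at 0 °C should give the 1,3-diol F1 as a mixture of epimers at the new carbinol centre, which is destroyed later. Treatment with KH in DMF at 0 °C → rt should then close ring C by the same O1–C8a SNAr on the fluoroarene, a closure known from fluoroarene-based flavan syntheses; the other alkoxide cannot cyclise, and without a carbonyl neither retro-aldol nor elimination is possible. This gives the flavan-4-ol F2, and oxidation with Dess–Martin periodinane (NaHCO3, CH2Cl2) returns to the route at 22.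

2. Step 7. Poor facial selectivity or slow boryl addition at the hindered, electron-rich β-carbon may occur. The fallback sets out from 17. Juliá–Colonna epoxidation (poly-D-leucine, urea–H2O2, DBU, THF) should give the (2S,3R)-epoxy ketone F3. Reductive cleavage of its Cα–O bond with SmI2 (THF/MeOH, −90 °C) keeps the benzylic C–O bond and returns to the route at 20.

3. Step 5. Incomplete in situ protection (butyl addition to the aldehyde), incomplete ring metalation, or consumption of prenyl bromide by excess n-BuLi may occur. The fallback sets out from 11. O-alkylation with tert-butyl 2-methylbut-3-en-2-yl carbonate and Pd(PPh3)4 (THF, 0 °C → rt) should give the 1,1-dimethylallyl ether F4. Aromatic Claisen rearrangement (PhNEt2, heat) into the only free ortho position, C2, should give the ortho-prenyl phenol F5, and MOM protection (NaH, MOMCl, DMF) returns to the route at 16.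

**Further compounds**

F1 | step 8 | (1S)-3-[6-fluoro-2,4-bis(methoxymethoxy)-3-(3-methylbut-2-en-1-yl)phenyl]-1-[4-methoxy-3-(methoxymethoxy)-2-(3-methylbut-2-en-1-yl)phenyl]propane-1,3-diol (both C3 epimers) | COc1ccc([C@@H](O)CC(O)c2c(F)cc(OCOC)c(CC=C(C)C)c2OCOC)c(CC=C(C)C)c1OCOC
F2 | step 8 | (2S)-2-[4-methoxy-3-(methoxymethoxy)-2-(3-methylbut-2-en-1-yl)phenyl]-5,7-bis(methoxymethoxy)-6-(3-methylbut-2-en-1-yl)-3,4-dihydro-2H-chromen-4-ol (both C4 epimers) | COc1ccc([C@@H]2CC(O)c3c(cc(OCOC)c(CC=C(C)C)c3OCOC)O2)c(CC=C(C)C)c1OCOC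
F3 | step 7 | [6-fluoro-2,4-bis(methoxymethoxy)-3-(3-methylbut-2-en-1-yl)phenyl]{(2S,3R)-3-[4-methoxy-3-(methoxymethoxy)-2-(3-methylbut-2-en-1-yl)phenyl]oxiran-2-yl}methanone | COc1ccc([C@H]2O[C@@H]2C(=O)c2c(F)cc(OCOC)c(CC=C(C)C)c2OCOC)c(CC=C(C)C)c1OCOC
F4 | step 5 | 4-methoxy-3-[(2-methylbut-3-en-2-yl)oxy]benzaldehyde | COc1ccc(C=O)cc1OC(C)(C)C=C
F5 | step 5 | 3-hydroxy-4-methoxy-2-(3-methylbut-2-en-1-yl)benzaldehyde | COc1ccc(C=O)c(CC=C(C)C)c1O
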